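The ratio of G to Q at the last reading is 5.02 in the delta run and 3.52 in the beta run, and with the scatter on small Q readings neither has the better claim, so pooling the two you can read the share of G (the selectivity) as near 80.6 % at 10.0 min.

| flask | Z | remark | time |
|---|---|---|---|
| theta | 0.50 M | run made earlier |  |
| delta | 0.25 M | run made earlier |  |
| beta | 1 M | run made earlier |  |
| violet | 0.50 M | one stirred flow tank at steady state, fed with the mixture as stated, mean residence time 40.0 min |  |
| ochre | 0.50 M | a single well-mixed tank run continuously and read at steady state, 8.0 min in it on average |  |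
| green | 0.50 M | a closed flask charged with all of it at once and left for 8.0 min | 8.0 min |

| run | time / min | G / % | Q / % |
|---|---|---|---|
| theta | 0.417 | 0.2 | 0.5 |
| theta | 0.667 | 0 | 0 |
| theta | 1.00 | 0 | 1.6 |
| theta | 2.00 | 2.4 | 1.2 |
| theta | 3.00 | 5.4 | 0.3 |
| theta | 5.00 | 9.3 | 2.1 |
| delta | 0.833 | 0.7 | 0.2 |
| delta | 1.33 | 1.2 | 0.8 |
| delta | 2.00 | 3.0 | 0.8 |
| delta | 4.00 | 6.6 | 1.2 |
| delta | 6.00 | 12.6 | 2.1 |
| delta | 10.0 | 20.6 | 4.1 |
| beta | 1.50 | 1.3 | 0 |
| beta | 3.00 | 5.2 | 1.4 |
| beta | 5.00 | 7.4 | 2.7 |
| beta | 6.00 | 13.0 | 2.3 |
| beta | 8.00 | 17.9 | 1.9 |
| beta | 10.0 | 19.7 | 5.6 |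

(each reading ± 1 percentage point)

- the stated concentrations are those of everything mixed, before any reaction; amounts are the same in each set-up
- the earlier runs were read with a standard deviation of 1 percentage point
- the earlier runs were made in a closed, stirred flask

- the set-up with the highest share of G in all that became G or Q, at the outlet or at the end ("none" if the first two lie within 2 percentage points) (violet / ochre / green / none)
- share of G in all that became G or Q, at the outlet or at the end, violet
- share of G in all that became G or Q, at the outlet or at the end, ochre
- share of G in all that became G or Q, at the outlet or at the end, green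

Take the settings in turn. By hand, a step that felt the concentration would move the percentages with the charge of Z. But 0.25 M gives 20.6 % of G at 10.0 min and 1 M gives 19.7 %, so I expect the charge to do little. Next comes time. G and Q together reach 24.7 % in the delta run, so the other 75.3 % stands as something else at that reading, and the share there need not be an end state. Green stops earlier, at 8.0 min, so its share lies inside the readings, and I reckon about 80.6 %.

Last comes the vessel. A closed flask holds one age, while a stirred tank sends out a spread of ages (the residence-time distribution), and the part older than a time t is exp(-t/τ). In violet, 77.9 % of the outflow has stayed beyond the last reading. Call this part the overage. In ochre it is 28.7 %, less. No reading speaks for that part, so I won't call the tanks equal to green, and I name green best.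

The forecast gave 84 % for violet, 82.9 % for ochre, 82.6 % for green and best none, holding that “Percent-versus-time curves coincide at 0.25, 0.5 and 1 M, so every step is first order”.

The flasks give 57.8 % for violet, 73.9 % for ochre and 82.9 % for green, so the best is green.

    X → L (k = 0.120 min⁻¹)
    Z → X (k = 0.140 min⁻¹)
    J ⇌ E (K = 1.10, k = 0.660 min⁻¹)
    Z → J (k = 0.0720 min⁻¹)
    Z → D (k = 9.40 × 10⁻⁵ min⁻¹)
    X → G (k = 0.120 min⁻¹)
    L → Q (k = 0.0680 min⁻¹)

The shares fall in the order of the overage, 28.7 % for ochre and 77.9 % for violet. The green flask, read later at 20 min, has dropped to 65.0 %, lower than at 8.0 min. Taken at that age, the overage is 60.7 % in violet, whose 57.8 % lies below that closed share. In ochre it is 8.21 %, and its 73.9 % lies above it.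

The earlier runs and the new flask were computed on assumed constants; noise was put on by code.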